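**Plan**

- Retrosynthesis: after removal of two phenol silyl groups, the quinone ring is cut at C1–C2 and C3–C4. This excises C2(side chain)=C3H as a terminal alkyne and leaves C1(=O) and C4(=O) bonded to each other in the four-membered ring of a 3,6-dioxygenated benzocyclobutene-1,2-dione.
- Enabling feature: the quinone ring is a 1,4-diacylarene (C1, C4, C4a, C8a) bridged by a CR=CH unit, i.e. an alkyne inserted into a CO–CO bond. The 5,8-dioxygenated benzenoid ring makes the dione C2-symmetric, so the insertion has no regiochemical issue, and C3–H calls for a terminal alkyne.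
- Forward order: the benzenoid ring is bought; the four-membered ring is made by aryne/ketene acetal [2+2] cycloaddition and oxidised to the dione; methyl ethers are exchanged for silyl ethers early. Cobalt then inserts into the CO–CO bond, and alkyne insertion/reductive elimination gives the quinone ring.
- The alkyne partner already carries the whole side chain and the senecioate ester; a last fluoride step unveils the naphthazarin.
- Stereochemistry: the single (S) centre comes from Noyori asymmetric transfer hydrogenation of a silyl ynone and is never a reacting centre afterwards.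

Key step: step 12

Assumption: the target is a naphthazarin whose 1,4- and 5,8-quinone tautomers interconvert rapidly; it is drawn and made as the tautomer given. Dative P–Co and N–Co bonds in the SMILES of the cobalt complexes are written with formal charges.

**Route**

Step 1
Reactants: 1 2-bromo-1,4-dimethoxybenzene; 2 1,1-dimethoxyethene (ketene dimethyl acetal)
Product: 5 3,6-dimethoxybenzocyclobuten-1(2H)-one, via 3,6-dimethoxybenzyne 3 (not isolated), via dimethyl ketal 4 (not isolated)
Conditions: NaNH2 (2.2 equiv), 2 (2 equiv), THF, reflux; then 1 M aq. HCl, THF, rt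
Reagents that add atoms: water, O
Why: Amide dehydrobrominates 1 to the symmetric aryne 3, which undergoes a stepwise [2+2] cycloaddition with the electron-rich ketene acetal (aryne–ketene acetal benzocyclobutenone synthesis); the symmetry of 3 removes any regiochemical question and mild acid unmasks the ketone.

Step 2
Reactants: 5 3,6-dimethoxybenzocyclobuten-1(2H)-one
Product: 6 2,2-dibromo-3,6-dimethoxybenzocyclobuten-1(2H)-one
Conditions: NBS (2.2 equiv), (BzO)2 (cat.), CCl4, reflux, hν
Reagents that add atoms: N-bromosuccinimide, O=C1CCC(=O)N1Br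
Why: Wohl–Ziegler radical bromination at the only sp3 C–H position, which is benzylic and α to the carbonyl; non-polar radical conditions disfavour ring bromination and no enol is required.

Step 3
Reactants: 6 2,2-dibromo-3,6-dimethoxybenzocyclobuten-1(2H)-one
Product: 7 3,6-dimethoxybenzocyclobutene-1,2-dione
Conditions: AgOCOCF3 (2.2 equiv), MeCN–H2O, 50 °C
Reagents that add atoms: water, O
Why: Silver-assisted hydrolysis of a gem-dibromide to a ketone; the acidic medium avoids the hydroxide-induced cleavage to which the strained 1,2-dione is prone.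

Step 4
Reactants: 7 3,6-dimethoxybenzocyclobutene-1,2-dione
Product: 8 3,6-dihydroxybenzocyclobutene-1,2-dione
Conditions: BBr3 (3 equiv), CH2Cl2, −78 to 0 °C; aq. work-up
Reagents that add atoms: none
Why: BBr3 cleavage of aryl methyl ethers, done here on a robust small molecule so that no harsh dealkylation is needed later in the presence of the side chain.

Step 5
Reactants: 8 3,6-dihydroxybenzocyclobutene-1,2-dione
Product: 9 3,6-bis(tert-butyldimethylsilyloxy)benzocyclobutene-1,2-dione
Conditions: TBSCl (2.5 equiv), imidazole, DMF, 0 °C to rt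
Reagents that add atoms: tert-butyldimethylsilyl chloride, CC(C)(C)[Si](C)(C)Cl
Why: Standard phenol silylation; the silyl ethers tolerate the neutral cobalt chemistry and are later removed by fluoride without base or strong Lewis acid.

Step 6
Reactants: 10 4-methylpent-3-enoic acid
Product: 12 N-methoxy-N,4-dimethylpent-3-enamide, via acyl imidazole 11 (not isolated)
Conditions: CDI (1.1 equiv), CH2Cl2, rt; then MeNHOMe·HCl (1.2 equiv), rt
Reagents that add atoms: N,O-dimethylhydroxylamine hydrochloride, CNOC.Cl
Why: Carbonyldiimidazole activation followed by aminolysis (Weinreb amide formation) under conditions too mild to move the β,γ-double bond into conjugation.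

Step 7
Reactants: 12 N-methoxy-N,4-dimethylpent-3-enamide; 13 ethynyltrimethylsilane
Product: 15 6-methyl-1-(trimethylsilyl)hept-5-en-1-yn-3-one, via lithium acetylide 14 (not isolated)
Conditions: 13, n-BuLi, THF, −78 °C; then 12, −78 to 0 °C; cold sat. aq. NH4Cl
Reagents that add atoms: none
Why: Weinreb ketone synthesis; the chelated tetrahedral adduct prevents over-addition and keeps the acidic α-CH2 of the ynone masked until the cold, mildly acidic quench.

Step 8
Reactants: 15 6-methyl-1-(trimethylsilyl)hept-5-en-1-yn-3-one
Product: 16 (S)-6-methyl-1-(trimethylsilyl)hept-5-en-1-yn-3-ol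
Conditions: Ru(p-cymene)[(S,S)-TsDPEN] (16-electron amido complex, 1 mol %), i-PrOH, rt
Reagents that add atoms: none
Why: Noyori asymmetric transfer hydrogenation of an ynone; the alkynyl group takes the place of the aryl group of acetophenone in the transition state, so the (S,S)-catalyst should give the (S)-propargylic alcohol, and the base-free conditions leave alkene, alkyne and the enolisable CH2 alone.

Step 9
Reactants: 16 (S)-6-methyl-1-(trimethylsilyl)hept-5-en-1-yn-3-ol
Product: 17 (S)-6-methylhept-5-en-1-yn-3-ol
Conditions: K2CO3 (cat.), MeOH, rt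
Reagents that add atoms: none
Why: Methoxide-induced protiodesilylation of the alkynylsilane; the carbinol centre is not involved.

Step 10
Reactants: 17 (S)-6-methylhept-5-en-1-yn-3-ol; 18 3-methylbut-2-enoic acid
Product: 19 (S)-6-methylhept-5-en-1-yn-3-yl 3-methylbut-2-enoate
Conditions: DCC (1.2 equiv), DMAP (cat.), CH2Cl2, 0 °C to rt
Reagents that add atoms: none
Why: Steglich esterification; acylation takes place at oxygen, so the C–O bond of the stereocenter is untouched and the configuration is retained.

Step 11
Reactants: 9 3,6-bis(tert-butyldimethylsilyloxy)benzocyclobutene-1,2-dione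
Product: 21 chloro(dimethylglyoxime)(pyridine)[3,6-bis(tert-butyldimethylsilyloxy)phthaloyl]cobalt(III), via bis(phosphine) cobaltacycle 20 (not isolated)
Conditions: ClCo(PPh3)3 (1.05 equiv), benzene, rt, Ar; then dimethylglyoxime (1.1 equiv), pyridine, rt; trituration with Et2O
Reagents that add atoms: chlorotris(triphenylphosphine)cobalt(I), Cl[Co-3]([P+](c1ccccc1)(c1ccccc1)c1ccccc1)([P+](c1ccccc1)(c1ccccc1)c1ccccc1)[P+](c1ccccc1)(c1ccccc1)c1ccccc1; dimethylglyoxime, CC(=NO)C(C)=NO; pyridine, c1ccncc1
Why: Oxidative addition of electron-rich Co(I) into the strained CO–CO bond of the four-membered ring gives the five-membered phthaloylcobalt metallacycle, and exchange of the phosphines for dimethylglyoxime/pyridine gives the phosphine-free, air-stable complex used for alkyne insertion.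

Step 12
Reactants: 21 chloro(dimethylglyoxime)(pyridine)[3,6-bis(tert-butyldimethylsilyloxy)phthaloyl]cobalt(III); 19 (S)-6-methylhept-5-en-1-yn-3-yl 3-methylbut-2-enoate
Product: 22 (S)-1-[5,8-bis(tert-butyldimethylsilyloxy)-1,4-dioxo-1,4-dihydronaphthalen-2-yl]-4-methylpent-3-en-1-yl 3-methylbut-2-enoate
Conditions: 19 (1.5 equiv), CoCl2·6H2O (1.5 equiv, Lewis-acid promoter), ClCH2CH2Cl, 75 °C, Ar; aerobic work-up
Reagents that add atoms: none
Why: The Lewis acid opens a coordination site on the Co(III) diacyl complex, the terminal alkyne of 19 binds and inserts into one Co–acyl bond to give a seven-membered cobaltacycle, and C(sp2)–C(acyl) reductive elimination expels cobalt and closes the six-membered quinone ring; the four carbons of the former cyclobutenedione ring, held in the five-membered cobaltacycle of 21, are thereby expanded by the two alkyne carbons. The closest known reaction type is the phthaloylcobalt–alkyne naphthoquinone synthesis (cobalt-mediated alkyne insertion into benzocyclobutenediones), of which this is a direct application. The ring is closed by reductive elimination from the metallacycle, a formal [4+2] annulation of the 1,4-diacyl unit with the alkyne, not by an ionic or pericyclic cyclisation. No new stereocenter is formed, and the propargylic C–O stereocenter of 19 is a spectator because no bond to it is broken and no cation or enolate is generated at it under these neutral conditions. Regioselectivity is not needed, since the 3,6-disubstituted phthaloyl unit is C2-symmetric and both insertion senses give 22. The step needs chemoselectivity for the alkyne over the trisubstituted alkene and the enoate, which the far higher insertion aptitude of alkynes should secure, and reductive elimination from the chelated metallacycle must outpace β-acyloxy elimination.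

Step 13
Reactants: 22 (S)-1-[5,8-bis(tert-butyldimethylsilyloxy)-1,4-dioxo-1,4-dihydronaphthalen-2-yl]-4-methylpent-3-en-1-yl 3-methylbut-2-enoate
Product: 23 alkannin β,β-dimethylacrylate
Conditions: HF·pyridine, THF, 0 °C to rt, in the dark
Reagents that add atoms: none
Why: Fluoride-driven cleavage of the two aryl silyl ethers (strong Si–F bond, stabilised peri-hydrogen-bonded phenols as leaving groups) under non-basic conditions that should leave the secondary ester, both alkenes and the stereocenter untouched.

**Compound list**

1 | 2-bromo-1,4-dimethoxybenzene | COc1ccc(OC)c(Br)c1 | starting material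
2 | 1,1-dimethoxyethene (ketene dimethyl acetal) | C=C(OC)OC | starting material
3 | 3,6-dimethoxybenzyne | COC1=CC=C(OC)C#C1 | intermediate
4 | 3,6-dimethoxybenzocyclobutenone dimethyl ketal (2,5,7,7-tetramethoxybicyclo[4.2.0]octa-1,3,5-triene) | COc1ccc(OC)c2c1CC2(OC)OC | intermediate
5 | 3,6-dimethoxybenzocyclobuten-1(2H)-one | COc1ccc(OC)c2c1CC2=O | intermediate
6 | 2,2-dibromo-3,6-dimethoxybenzocyclobuten-1(2H)-one | COc1ccc(OC)c2c1C(Br)(Br)C2=O | intermediate
7 | 3,6-dimethoxybenzocyclobutene-1,2-dione | COc1ccc(OC)c2c1C(=O)C2=O | intermediate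
8 | 3,6-dihydroxybenzocyclobutene-1,2-dione | Oc1ccc(O)c2c1C(=O)C2=O | intermediate
9 | 3,6-bis(tert-butyldimethylsilyloxy)benzocyclobutene-1,2-dione | CC(C)(C)[Si](C)(C)Oc1ccc(O[Si](C)(C)C(C)(C)C)c2c1C(=O)C2=O | intermediate
10 | 4-methylpent-3-enoic acid | CC(C)=CCC(=O)O | starting material
11 | 1-(4-methylpent-3-enoyl)imidazole | CC(C)=CCC(=O)n1ccnc1 | intermediate
12 | N-methoxy-N,4-dimethylpent-3-enamide | CC(C)=CCC(=O)N(C)OC | intermediate
13 | ethynyltrimethylsilane | C#C[Si](C)(C)C | starting material
14 | lithium (trimethylsilyl)acetylide | [Li]C#C[Si](C)(C)C | intermediate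
15 | 6-methyl-1-(trimethylsilyl)hept-5-en-1-yn-3-one | CC(C)=CCC(=O)C#C[Si](C)(C)C | intermediate
16 | (S)-6-methyl-1-(trimethylsilyl)hept-5-en-1-yn-3-ol | CC(C)=CC[C@H](O)C#C[Si](C)(C)C | intermediate
17 | (S)-6-methylhept-5-en-1-yn-3-ol | CC(C)=CC[C@H](O)C#C | intermediate
18 | 3-methylbut-2-enoic acid (senecioic acid) | CC(C)=CC(=O)O | starting material
19 | (S)-6-methylhept-5-en-1-yn-3-yl 3-methylbut-2-enoate | CC(C)=CC[C@H](OC(=O)C=C(C)C)C#C | intermediate
20 | chlorobis(triphenylphosphine)[3,6-bis(tert-butyldimethylsilyloxy)phthaloyl]cobalt(III) | CC(C)(C)[Si](C)(C)Oc1ccc(O[Si](C)(C)C(C)(C)C)c2c1C(=O)[Co-2](Cl)([P+](c1ccccc1)(c1ccccc1)c1ccccc1)([P+](c1ccccc1)(c1ccccc1)c1ccccc1)C2=O | intermediate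
21 | chloro(dimethylglyoxime)(pyridine)[3,6-bis(tert-butyldimethylsilyloxy)phthaloyl]cobalt(III) | CC1=[N+](O)[Co-3]2(Cl)([n+]3ccccc3)(C(=O)c3c(O[Si](C)(C)C(C)(C)C)ccc(O[Si](C)(C)C(C)(C)C)c3C2=O)[N+](O)=C1C | intermediate
22 | (S)-1-[5,8-bis(tert-butyldimethylsilyloxy)-1,4-dioxo-1,4-dihydronaphthalen-2-yl]-4-methylpent-3-en-1-yl 3-methylbut-2-enoate | CC(C)=CC[C@H](OC(=O)C=C(C)C)C1=CC(=O)c2c(O[Si](C)(C)C(C)(C)C)ccc(O[Si](C)(C)C(C)(C)C)c2C1=O | intermediate
23 | alkannin β,β-dimethylacrylate, (S)-1-(5,8-dihydroxy-1,4-dioxo-1,4-dihydronaphthalen-2-yl)-4-methylpent-3-en-1-yl 3-methylbut-2-enoate | CC(C)=CC[C@H](OC(=O)C=C(C)C)C1=CC(=O)c2c(O)ccc(O)c2C1=O | target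

**Step count**

Total: 13 steps. Longest linear sequence: 8 steps (steps 1–5, 11, 12, 13, from 1); the alkyne branch is 5 steps (6–10) and joins at step 12.

**Steps most likely to fail, with fallbacks**

1. Step 12. The propargylic acyloxy group may be lost before ring closure, by β-acyloxy elimination from the alkenylcobalt intermediate or by a Lewis-acid-induced 1,3-acyloxy shift, so that the alkyne is consumed without forming the quinone. The fallback moves the ester bond formation to the end and sets out from 17 (with 21 as partner). The alcohol 17 is silylated (TBSCl, imidazole, DMF) to (S)-tert-butyldimethyl[(6-methylhept-5-en-1-yn-3-yl)oxy]silane F1, whose propargylic silyl ether is a poor leaving group. F1 is inserted into 21 (CoCl2·6H2O, ClCH2CH2Cl, 75 °C) to give (S)-2-[1-(tert-butyldimethylsilyloxy)-4-methylpent-3-enyl]-5,8-bis(tert-butyldimethylsilyloxy)-1,4-naphthoquinone F2. HF·pyridine then removes all three silyl groups to give alkannin F3. The side-chain hydroxyl of F3, the only one not held in a peri hydrogen bond, is acylated with 18 (DCC, DMAP, CH2Cl2), and the route is rejoined at 23.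

2. Step 2. Electrophilic bromination of the electron-rich dimethoxyarene ring may compete with radical bromination of the CH2 group. The fallback deactivates the ring before the oxidation and sets out from 5. BBr3 gives 3,6-dihydroxybenzocyclobuten-1(2H)-one F4, and Ac2O/pyridine gives 3,6-diacetoxybenzocyclobuten-1(2H)-one F5, in which the acetoxy groups are only weakly activating. Wohl–Ziegler dibromination then gives 2,2-dibromo-3,6-diacetoxybenzocyclobuten-1(2H)-one F6, and AgOCOCF3 in aqueous MeCN gives 3,6-diacetoxybenzocyclobutene-1,2-dione F7. Acid hydrolysis of the aryl acetates (2 M HCl, aqueous dioxane, 50 °C) rejoins the route at 8.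

3. Step 8. Hydride transfer may discriminate the two ketone faces incompletely, or the β,γ-unsaturated ynone may enolise and move its double bond into conjugation during the reduction. The fallback sets the stereocenter by reagent-controlled allylation and never makes the ynone; it sets out from 13. Lithiation and formylation (n-BuLi; DMF) give 3-(trimethylsilyl)propynal F8. Brown allylation with (−)-B-allyldiisopinocampheylborane at −78 °C (the reagent that gives the (S)-carbinol from benzaldehyde, the alkynyl group taking the place of phenyl) gives (S)-1-(trimethylsilyl)hex-5-en-1-yn-3-ol F9. Cross-metathesis of F9 with 2-methyl-2-butene (Grubbs second-generation catalyst, CH2Cl2, 40 °C) turns the allyl into the prenyl group and rejoins the route at 16.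

**Further compounds**

F1 | step 12 | (S)-tert-butyldimethyl[(6-methylhept-5-en-1-yn-3-yl)oxy]silane | CC(C)=CC[C@H](O[Si](C)(C)C(C)(C)C)C#C
F2 | step 12 | (S)-2-[1-(tert-butyldimethylsilyloxy)-4-methylpent-3-enyl]-5,8-bis(tert-butyldimethylsilyloxy)-1,4-naphthoquinone | CC(C)=CC[C@H](O[Si](C)(C)C(C)(C)C)C1=CC(=O)c2c(O[Si](C)(C)C(C)(C)C)ccc(O[Si](C)(C)C(C)(C)C)c2C1=O
F3 | step 12 | alkannin | CC(C)=CC[C@H](O)C1=CC(=O)c2c(O)ccc(O)c2C1=O
F4 | step 2 | 3,6-dihydroxybenzocyclobuten-1(2H)-one | Oc1ccc(O)c2c1CC2=O
F5 | step 2 | 3,6-diacetoxybenzocyclobuten-1(2H)-one | CC(=O)Oc1ccc(OC(C)=O)c2c1CC2=O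
F6 | step 2 | 2,2-dibromo-3,6-diacetoxybenzocyclobuten-1(2H)-one | CC(=O)Oc1ccc(OC(C)=O)c2c1C(Br)(Br)C2=O
F7 | step 2 | 3,6-diacetoxybenzocyclobutene-1,2-dione | CC(=O)Oc1ccc(OC(C)=O)c2c1C(=O)C2=O
F8 | step 8 | 3-(trimethylsilyl)propynal | C[Si](C)(C)C#CC=O
F9 | step 8 | (S)-1-(trimethylsilyl)hex-5-en-1-yn-3-ol | C=CC[C@H](O)C#C[Si](C)(C)C
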